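Larch and birch carry the same charge, but larch at 75 °C levels off lower than birch at 90 °C, 20.3% of target at 720 min against a shoulder of 27.5% at 120 min, and birch is still falling, to 24.2% at 360 min. Birch is the flask you are asked about.

| setting | birch | larch | flask |
|---|---|---|---|
| starting material | 0.050 M | 0.050 M | 0.050 M |
| reagent | 1 equiv | 1 equiv | 1.00 equiv |
| temperature | 90 °C | 75 °C | 90 °C |
| remark | the very flask that is asked about, followed so far | run made earlier |  |
| time |  |  | 6.0 h |

| run | time / min | target / % |
|---|---|---|
| birch | 30.0 | 31.8 |
| birch | 50.0 | 28.6 |
| birch | 80.0 | 27.8 |
| birch | 120 | 27.5 |
| birch | 240 | 26.0 |
| birch | 360 | 24.2 |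
| larch | 60.0 | 50.4 |
| larch | 120 | 34.5 |
| larch | 180 | 27.9 |
| larch | 240 | 22.5 |
| larch | 480 | 20.4 |
| larch | 720 | 20.3 |

(each reading ± 1 percentage point)

- Sunday's: at 6.0 h take out 90% of the target then present, then wait 6.0 h
- Saturday's: at 6.0 h raise the temperature by 15 K, then wait 6.0 h
- Thursday's: change nothing and wait 6.0 h more
- Friday's: at 6.0 h add reagent, 100% of the amount charged, then wait 6.0 h

- target that was removed still counts
- steps that have been proposed: starting material + reagent <-> target + released group; target <-> isomer of the product; starting material + released group -> side product
- additions bring no volume worth counting

* target, in percent of the starting material first charged, at 6.0 h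
* the remedy with the largest gain of target, or "none" below 2 percentage points (Sunday's / Saturday's / Thursday's / Friday's / none)
* target present, with what was taken out counted in, in percent of the starting material first charged, after Sunday's
* target present, with what was taken out counted in, in percent of the starting material first charged, after Thursday's

Count half-lives first. The excess of target over the last larch reading shrinks at a pace that gives a half-life of 55.4 min, so that last reading stands 13.0 half-lives out. The birch readings, measured against the one at 120 min, give about 10.2 min, and 6.0 h holds 35.4 of those. Because each half-life is so short against the time of the late readings, those readings show the balance between target and isomer, not the speed of their exchange.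

Running the larch excess back to time zero gives a pool of 84.1%. I take the same pool for birch, since the charge is the same. Now define the relaxed share, [target]/([target]+[isomer]) once the two have equilibrated: 24.1% in larch and 32.7% in birch. The birch shoulder stands higher because the hotter flask holds the larger share.

The later birch drift I read as a shrinking pool, now 74.0%. So you have about 24.2% of target, give or take 1 percentage point. Sunday's takes out 21.8%, and the wait is again 35.4 half-lives, so the share rebuilds on what stays. Counted in, that makes 38.9% before any further loss of pool. Saturday's, credited with the rise in share seen between larch and birch, gains about 6.3 points, less than Sunday's. Thursday's keeps the share on a shrinking pool, so target falls.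

The forecast gives 24.3% now, 20% after Thursday's and 37% after Sunday's, its choice, where the isomer “re-equilibrates back to target”.

The flask gives 25.0%, then 39.3% after Sunday's and 23.5% after Thursday's. The best remedy is Sunday's, with a gain of 14 points against 2.2 points for Saturday's.

    starting material + reagent ⇌ target + released group (K = 30.0, k = 0.150 L mol⁻¹ s⁻¹, Ea = 80.0 kJ mol⁻¹, ΔH = −14.0 kJ mol⁻¹)
    target ⇌ isomer of the product (K = 2.10, k = 0.00100 s⁻¹, Ea = 118 kJ mol⁻¹, ΔH = −27.0 kJ mol⁻¹)
    starting material + released group → side product (k = 0.00610 L mol⁻¹ s⁻¹, Ea = 59.0 kJ mol⁻¹)
    (constants at 90 °C)

At 360 min this flask holds a pool of 78.1%, and the share of it is 25.5%, against 25.0% of target present. The neighbour flask is this flask with 0.250 equiv of reagent, here the limiting reagent, with 0.0143% of its own charge left and 50.7% of starting material unreacted. Its temperature is unchanged, and the relaxation half-life of 7.83 min is short against the time, so the same share applies to its far smaller pool of 25.0%. That gives 8.18% of target, and the neighbour flask holds 8.06%.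

(The earlier runs and the new flask come from a simulation with constants of no real substance, and the scatter is random.)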